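**Plan**

- Retrosynthetic cuts: the C4–Br and C5–Cl bonds (back to a C4=C5 alkene), the carbocycle bond C1–C6 (two-atom ring expansion of a cyclobutanol), the isopropenyl–ring bond, the oxane O–C6 bond (bromoetherification), the carbocycle bond C2–C3 (semipinacol shift of an epoxy cyclopropanol) and the cyclopropane itself, back to geraniol.
- Forward order: epoxide → cyclopropanol → cyclobutanone (3→4) → bromo-oxane → 2-isopropenylcyclobutanol → cyclohexenol (4→6) → carbinol reset → halogen pair.
- Enabling feature: the C1 carbinol together with the C4-Br/C5-Cl pair (a masked C4=C5 alkene carrying the methyl) makes the carbocycle a 3-methylcyclohex-3-en-1-ol. That is the product pattern of the alkoxide-accelerated [1,3] shift of a 2-(prop-1-en-2-yl)cyclobutan-1-ol, in which the isopropenyl group fixes where the methyl ends up.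
- Stereochemistry: oxane C2 and carbocycle C2 come from the Sharpless epoxide of geraniol (C2 by inversion in the semipinacol shift). Oxane C5 comes from the chair-like anti bromoetherification. C1 is set by L-Selectride. C4/C5 come from anti chlorohydroxylation followed by halide exchange and the diaxial-to-diequatorial dihalide interchange.

Key step: step 8

Remark: the diequatorial Br/Cl arrangement of the target is assumed to be thermodynamically preferred over its diaxial isomer with the halogens interchanged; step 12 relies on this.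

Step 1
Reactants: 1 geraniol
Product: 2 [(2S,3S)-3-methyl-3-(4-methylpent-3-en-1-yl)oxiran-2-yl]methanol
Conditions: Ti(OiPr)4 (cat.), L-(+)-diethyl tartrate (cat.), t-BuOOH, 4 Å MS, CH2Cl2, −20 °C
Reagents that add atoms: tert-butyl hydroperoxide CC(C)(C)OO
Why: Katsuki–Sharpless asymmetric epoxidation acts only on the allylic 2,3-alkene, and the L-(+)-tartrate catalyst should give the (2S,3S)-epoxide, which holds the later oxane C2 configuration and, after inversion, that of carbocycle C2.

Step 2
Reactants: 2 [(2S,3S)-3-methyl-3-(4-methylpent-3-en-1-yl)oxiran-2-yl]methanol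
Product: 4 methyl (2R,3S)-3-methyl-3-(4-methylpent-3-en-1-yl)oxirane-2-carboxylate, via epoxy acid 3 (not isolated)
Conditions: TEMPO (cat.), PhI(OAc)2, MeCN–pH 7 buffer, 0 °C to rt; then TMSCHN2, toluene–MeOH, 0 °C
Reagents that add atoms: water O; trimethylsilyldiazomethane C[Si](C)(C)C=[N+]=[N-]
Why: the nitroxyl/iodine(III) oxidation of a primary alcohol to the acid tolerates epoxide and trisubstituted alkene, and immediate esterification with the diazoalkane should avoid decarboxylative opening of the glycidic acid.

Step 3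
Reactants: 4 methyl (2R,3S)-3-methyl-3-(4-methylpent-3-en-1-yl)oxirane-2-carboxylate
Product: 5 1-[(2S,3S)-3-methyl-3-(4-methylpent-3-en-1-yl)oxiran-2-yl]cyclopropan-1-ol
Conditions: EtMgBr (slow addition), Ti(OiPr)4 (0.5 equiv), THF, 0 °C to rt
Reagents that add atoms: ethylmagnesium bromide CC[Mg]Br
Why: in the Kulinkovich reaction the titanacyclopropane formed from EtMgBr adds twice to the ester carbon as a 1,2-dicarbanion, giving the cyclopropanol without a new stereocentre and without touching the epoxide centres.

Step 4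
Reactants: 5 1-[(2S,3S)-3-methyl-3-(4-methylpent-3-en-1-yl)oxiran-2-yl]cyclopropan-1-ol
Product: 6 (2S)-2-[(2S)-2-hydroxy-6-methylhept-5-en-2-yl]cyclobutan-1-one
Conditions: BF3·OEt2 (cat.), CH2Cl2, −78 °C
Reagents that add atoms: none
Why: semipinacol rearrangement of an α-hydroxy epoxide, in which a cyclopropane bond migrates anti to the C–O bond of the secondary epoxide carbon (inversion there, strain release and carbonyl formation favouring this cleavage over ionisation at the tertiary carbon), while the tertiary C–O centre is retained.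

Step 5
Reactants: 6 (2S)-2-[(2S)-2-hydroxy-6-methylhept-5-en-2-yl]cyclobutan-1-one
Product: 7 (2S)-2-[(2S,5R)-5-bromo-2,6,6-trimethyloxan-2-yl]cyclobutan-1-one
Conditions: 2,4,4,6-tetrabromocyclohexa-2,5-dien-1-one, MeNO2, 0 °C
Reagents that add atoms: 2,4,4,6-tetrabromocyclohexa-2,5-dien-1-one O=C1C(Br)=CC(Br)(Br)C=C1Br
Why: bromonium-induced 6-endo (Markovnikov) etherification by the tertiary alcohol, where anti addition through a chair with the cyclobutanone-bearing group equatorial should place bromine equatorial and trans to that group (5R).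

Step 6
Reactants: 7 (2S)-2-[(2S,5R)-5-bromo-2,6,6-trimethyloxan-2-yl]cyclobutan-1-one
Product: 8 (2S)-2-[(2S,5R)-5-bromo-2,6,6-trimethyloxan-2-yl]-4-(prop-1-en-2-yl)cyclobutan-1-one (C-4 epimers)
Conditions: LiHMDS, THF, −78 °C; Pd2(dba)3 (cat.), XPhos (cat.), 2-bromopropene, rt; AcOH, −78 °C
Reagents that add atoms: 2-bromopropene CC(Br)=C
Why: palladium-catalysed α-alkenylation of a ketone enolate, in which the base should remove the unhindered α′-CH2 proton and not the methine next to the quaternary oxane carbon, the product rests as its dienolate and is C-protonated kinetically to keep the alkene out of conjugation, and the new centre is later lost.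

Step 7
Reactants: 8 (2S)-2-[(2S,5R)-5-bromo-2,6,6-trimethyloxan-2-yl]-4-(prop-1-en-2-yl)cyclobutan-1-one (C-4 epimers)
Product: 9 (2R)-2-[(2S,5R)-5-bromo-2,6,6-trimethyloxan-2-yl]-4-(prop-1-en-2-yl)cyclobutan-1-ol (C-1 and C-4 epimers)
Conditions: NaBH4, CeCl3·7H2O, MeOH, −40 °C
Reagents that add atoms: none
Why: Luche-type 1,2-reduction at low basicity, and the carbinol configuration does not matter because all diastereomers feed the same ring expansion.

Step 8
Reactants: 9 (2R)-2-[(2S,5R)-5-bromo-2,6,6-trimethyloxan-2-yl]-4-(prop-1-en-2-yl)cyclobutan-1-ol (C-1 and C-4 epimers)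
Product: 12 (6R)-6-[(2S,5R)-5-bromo-2,6,6-trimethyloxan-2-yl]-3-methylcyclohex-3-en-1-ol (C-1 epimers), via potassium cyclobutanolate 10 (not isolated), via potassium cyclohexenolate 11 (not isolated)
Conditions: KH, 18-crown-6, THF, 0 °C to rt; aq. NH4Cl
Reagents that add atoms: none
Why: Deprotonation gives the potassium cyclobutanolate, whose oxyanion weakens the adjacent ring bond to the isopropenyl-bearing carbon (strain release, allylic stabilisation), so the ring opens to an aldehyde tethered to a 2-methylallyl potassium unit or passes through the equivalent concerted [1,3] shift. The distal CH2 terminus of the allyl unit then adds to the carbonyl carbon, closing the cyclohexene by a 6-exo-trig addition to C=O and leaving the methyl-bearing alkene between the former isopropenyl carbon and the former ring carbon. The closest known reaction type is the alkoxide-accelerated vinylcyclobutane rearrangement of 2-vinylcyclobutanols to cyclohex-3-enols. The only new stereocentre is the carbinol carbon, which is not reliably controlled here and is reset in steps 9 and 10, whereas C-6 lies outside the breaking and forming bonds and should keep its configuration. The step needs six- over four-membered recombination and no base attack on the bromo-oxane: the first is thermodynamic (return to the cyclobutanolate is reversible, the cyclohexenolate is not), and the second rests on the equatorial, neopentyl-type C–Br bond, which has no antiperiplanar hydrogen for E2.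

Step 9
Reactants: 12 (6R)-6-[(2S,5R)-5-bromo-2,6,6-trimethyloxan-2-yl]-3-methylcyclohex-3-en-1-ol (C-1 epimers)
Product: 13 (6S)-6-[(2S,5R)-5-bromo-2,6,6-trimethyloxan-2-yl]-3-methylcyclohex-3-en-1-one
Conditions: Dess–Martin periodinane, NaHCO3, CH2Cl2, 0 °C
Reagents that add atoms: none
Why: buffered Dess–Martin oxidation erases the uncontrolled carbinol centre under neutral conditions that should neither move the β,γ-alkene into conjugation nor epimerise the α-centre.

Step 10
Reactants: 13 (6S)-6-[(2S,5R)-5-bromo-2,6,6-trimethyloxan-2-yl]-3-methylcyclohex-3-en-1-one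
Product: 14 (1S,6R)-6-[(2S,5R)-5-bromo-2,6,6-trimethyloxan-2-yl]-3-methylcyclohex-3-en-1-ol
Conditions: L-Selectride, THF, −78 °C
Reagents that add atoms: none
Why: the bulky hydride should attack the 2-substituted cyclohexanone along the equatorial trajectory, giving the axial alcohol cis to the equatorial oxanyl group (1S).

Step 11
Reactants: 14 (1S,6R)-6-[(2S,5R)-5-bromo-2,6,6-trimethyloxan-2-yl]-3-methylcyclohex-3-en-1-ol
Product: 15 (1R,3S,4R,6R)-4-[(2S,5R)-5-bromo-2,6,6-trimethyloxan-2-yl]-6-chloro-1-methylcyclohexane-1,3-diol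
Conditions: NCS, acetone–H2O, 0 °C to rt
Reagents that add atoms: N-chlorosuccinimide O=C1CCC(=O)N1Cl; water O
Why: chlorohydroxylation, in which the chloronium should form on the face anti to the axial hydroxyl and water should open it trans-diaxially at the tertiary carbon (Markovnikov, Fürst–Plattner), placing chlorine at the secondary carbon anti to the oxanyl group and the tertiary hydroxyl syn to it.

Step 12
Reactants: 15 (1R,3S,4R,6R)-4-[(2S,5R)-5-bromo-2,6,6-trimethyloxan-2-yl]-6-chloro-1-methylcyclohexane-1,3-diol
Product: 17 (1S,2R,4S,5S)-4-bromo-2-[(2S,5R)-5-bromo-2,6,6-trimethyloxan-2-yl]-5-chloro-5-methylcyclohexan-1-ol (target), via diaxial bromochloride 16 (not isolated)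
Conditions: TMSBr, CH2Cl2, −30 to 0 °C; NaHCO3, MeOH; then MeCN, 70 °C
Reagents that add atoms: bromotrimethylsilane C[Si](C)(C)Br
Why: the tertiary alcohol should be exchanged for bromide with retention through participation of the antiperiplanar chlorine, and the resulting trans-diaxial dihalide should then undergo the known diaxial-to-diequatorial 1,2-interchange of vicinal dihalides, each halogen staying on its own face, so that bromine ends equatorial at C4 (cis to the oxanyl group) and chlorine equatorial at C5.

**Compound list**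

1 | geraniol, (2E)-3,7-dimethylocta-2,6-dien-1-ol | OC/C=C(\C)CCC=C(C)C | starting material
2 | [(2S,3S)-3-methyl-3-(4-methylpent-3-en-1-yl)oxiran-2-yl]methanol | OC[C@@H]1O[C@@]1(C)CCC=C(C)C | intermediate
3 | (2R,3S)-3-methyl-3-(4-methylpent-3-en-1-yl)oxirane-2-carboxylic acid | OC(=O)[C@@H]1O[C@@]1(C)CCC=C(C)C | intermediate (not isolated)
4 | methyl (2R,3S)-3-methyl-3-(4-methylpent-3-en-1-yl)oxirane-2-carboxylate | COC(=O)[C@@H]1O[C@@]1(C)CCC=C(C)C | intermediate
5 | 1-[(2S,3S)-3-methyl-3-(4-methylpent-3-en-1-yl)oxiran-2-yl]cyclopropan-1-ol | OC1(CC1)[C@@H]2O[C@@]2(C)CCC=C(C)C | intermediate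
6 | (2S)-2-[(2S)-2-hydroxy-6-methylhept-5-en-2-yl]cyclobutan-1-one | O=C1CC[C@H]1[C@@](C)(O)CCC=C(C)C | intermediate
7 | (2S)-2-[(2S,5R)-5-bromo-2,6,6-trimethyloxan-2-yl]cyclobutan-1-one | O=C1CC[C@H]1[C@]2(C)CC[C@@H](Br)C(C)(C)O2 | intermediate
8 | (2S)-2-[(2S,5R)-5-bromo-2,6,6-trimethyloxan-2-yl]-4-(prop-1-en-2-yl)cyclobutan-1-one, C-4 left open (both epimers used) | O=C1C(C(C)=C)C[C@H]1[C@]2(C)CC[C@@H](Br)C(C)(C)O2 | intermediate
9 | (2R)-2-[(2S,5R)-5-bromo-2,6,6-trimethyloxan-2-yl]-4-(prop-1-en-2-yl)cyclobutan-1-ol, C-1 and C-4 left open | OC1C(C(C)=C)C[C@H]1[C@]2(C)CC[C@@H](Br)C(C)(C)O2 | intermediate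
10 | potassium alkoxide of 9 | [K+].[O-]C1C(C(C)=C)C[C@H]1[C@]2(C)CC[C@@H](Br)C(C)(C)O2 | intermediate (not isolated)
11 | potassium (6R)-6-[(2S,5R)-5-bromo-2,6,6-trimethyloxan-2-yl]-3-methylcyclohex-3-en-1-olate | [K+].[O-]C1CC(C)=CC[C@H]1[C@]2(C)CC[C@@H](Br)C(C)(C)O2 | intermediate (not isolated)
12 | (6R)-6-[(2S,5R)-5-bromo-2,6,6-trimethyloxan-2-yl]-3-methylcyclohex-3-en-1-ol, C-1 left open | OC1CC(C)=CC[C@H]1[C@]2(C)CC[C@@H](Br)C(C)(C)O2 | intermediate
13 | (6S)-6-[(2S,5R)-5-bromo-2,6,6-trimethyloxan-2-yl]-3-methylcyclohex-3-en-1-one | O=C1CC(C)=CC[C@H]1[C@]2(C)CC[C@@H](Br)C(C)(C)O2 | intermediate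
14 | (1S,6R)-6-[(2S,5R)-5-bromo-2,6,6-trimethyloxan-2-yl]-3-methylcyclohex-3-en-1-ol | O[C@H]1CC(C)=CC[C@H]1[C@]2(C)CC[C@@H](Br)C(C)(C)O2 | intermediate
15 | (1R,3S,4R,6R)-4-[(2S,5R)-5-bromo-2,6,6-trimethyloxan-2-yl]-6-chloro-1-methylcyclohexane-1,3-diol | O[C@H]1C[C@@](C)(O)[C@H](Cl)C[C@H]1[C@]2(C)CC[C@@H](Br)C(C)(C)O2 | intermediate
16 | (1S,2R,4R,5R)-5-bromo-2-[(2S,5R)-5-bromo-2,6,6-trimethyloxan-2-yl]-4-chloro-5-methylcyclohexan-1-ol | O[C@H]1C[C@@](C)(Br)[C@H](Cl)C[C@H]1[C@]2(C)CC[C@@H](Br)C(C)(C)O2 | intermediate (not isolated)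
17 | (1S,2R,4S,5S)-4-bromo-2-[(2S,5R)-5-bromo-2,6,6-trimethyloxan-2-yl]-5-chloro-5-methylcyclohexan-1-ol | CC1(C)O[C@](C)([C@@H]2C[C@H](Br)[C@@](C)(Cl)C[C@@H]2O)CC[C@H]1Br | target

Total step count: 12. Longest linear sequence: 12 steps (from geraniol).

**Steps most likely to fail**

1. Step 12. Ionisation of the tertiary carbinol may be outrun by acid cleavage of the bis-tertiary oxane ether or by E1 loss of HBr, and the dihalide interchange may stop at an unfavourable equilibrium. The fallback sets out from 14 and reaches the same bromonium ion by a kinetically controlled route. Alcohol 14 is silylated (TBSOTf, 2,6-lutidine) to the tert-butyldimethylsilyl ether of 14 F1. Buffered mCPBA should attack anti to the axial silyloxy group to give the α-epoxide F2. HBr in ether at 0 °C should open it trans-diaxially at the tertiary carbon to the bromohydrin F3. SOCl2/pyridine activates the secondary alcohol, the antiperiplanar tertiary bromine bridges and shifts, and chloride enters at the tertiary carbon to give the silyl ether of the target F4. HF·pyridine then returns the route to 17.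

2. Step 6. Self-condensation or ring opening of the strained cyclobutanone enolate at palladium, or drift of the new alkene into conjugation, may prevent the coupling. The fallback sets out from 7. The kinetic lithium enolate (LDA, −78 °C) is added to acetone to give the aldol adduct F5. Dehydration (SOCl2, pyridine) gives the conjugated isopropylidene ketone F6. Deprotonation at the γ-methyl (LDA, HMPA, −78 °C) and kinetic α-protonation with acetic acid return the route to 8.

3. Step 8. Proton transfer inside the ring-opened aldehyde/allyl-potassium pair (enolisation next to the oxanyl-bearing carbon) or base-induced loss of HBr from the bromo-oxane may compete with recombination. The fallback sets out from ketone 8 and uses a neutral photochemical 1,3-acyl shift (Norrish type I cleavage and allylic recombination, hν 300 nm, benzene), which should give cyclohexenone 13 directly. It rejoins the route at 13 and forms no compound outside the list (F0).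

**Further compounds**

F1 | step 12 | tert-butyldimethylsilyl ether of 14 | CC(C)(C)[Si](C)(C)O[C@H]1CC(C)=CC[C@H]1[C@]2(C)CC[C@@H](Br)C(C)(C)O2
F2 | step 12 | 3,4-epoxide of F1 with the oxirane oxygen anti to the silyloxy group | CC(C)(C)[Si](C)(C)O[C@H]1C[C@]3(C)O[C@@H]3C[C@H]1[C@]2(C)CC[C@@H](Br)C(C)(C)O2
F3 | step 12 | trans-diaxial bromohydrin (tertiary bromide syn to the silyloxy group, secondary hydroxyl anti) | CC(C)(C)[Si](C)(C)O[C@H]1C[C@@](C)(Br)[C@H](O)C[C@H]1[C@]2(C)CC[C@@H](Br)C(C)(C)O2
F4 | step 12 | tert-butyldimethylsilyl ether of 17 | CC(C)(C)[Si](C)(C)O[C@H]1C[C@](C)(Cl)[C@@H](Br)C[C@H]1[C@]2(C)CC[C@@H](Br)C(C)(C)O2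
F5 | step 6 | (2S)-2-[(2S,5R)-5-bromo-2,6,6-trimethyloxan-2-yl]-4-(2-hydroxypropan-2-yl)cyclobutan-1-one | O=C1C(C(C)(C)O)C[C@H]1[C@]2(C)CC[C@@H](Br)C(C)(C)O2
F6 | step 6 | (2S)-2-[(2S,5R)-5-bromo-2,6,6-trimethyloxan-2-yl]-4-(propan-2-ylidene)cyclobutan-1-one | O=C1C(=C(C)C)C[C@H]1[C@]2(C)CC[C@@H](Br)C(C)(C)O2
F0 | step 8 | none | none
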